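## The problem

The target 19 is a (3S,4R)-isoflavan-4-ol. A chroman (ring C) is fused to a 6,7,8-trimethoxylated ring A, a 2,5-dihydroxy-3,4-dimethoxyphenyl group (ring B) sits on C3, and a hydroxyl sits on C4. C3 and C4 are the only stereocentres. Ring B and the C4 hydroxyl are trans, so the hydrogen on C3 and the oxygen on C4 lie on the same face of ring C. C4 is an aryl carbinol and can be set by reagent control from a ketone; its oxygen is then the natural handle on C3, whereas C3 next to a C4 carbonyl would be an epimerisable α-aryl centre. The C4 hydroxyl is benzylic to a ring alkoxylated ortho and para to it and ionises with acid; the free 2'-hydroxyl would then close a pterocarpan, or water would be lost to the isoflav-3-ene. The ring B hydroquinone is oxidised to the quinone by air. The phenols must therefore be differentiated: O1 of ring A free for ring closure, ring B masked until a final neutral, reductive unveiling. The feature that opens the key step is the 1,3-relationship of O4 and O1 across C3: C2 is an oxygenated methylene, C4 carries oxygen, and the C3 hydrogen is cis to O4. That is the pattern left by adding an O4-bound Si–H across a C2=C3 alkene and oxidising the C2–Si bond.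

## Retrosynthesis

**19 to 18.** The two O–benzyl bonds on ring B are cut last. Benzyl is preferred to acid-labile groups, whose removal would ionise C4, and to silyl groups, which would not survive the ortho-metallated stage 12 of ring B. Compound 18 is no simpler in skeleton but is stable to air. The forward step must cleave two aryl benzyl ethers and spare the benzylic C4–O bond.

**18 to 17 and 16.** Ring C is opened at O1–C2, giving phenol diol 17 and, one protecting group back, triisopropylsilyl ether 16. The neighbouring cuts are worse: closure at C4–C4a would pass through a C4 cation and lose the configuration, and closure at O1–C8a needs a metal-catalysed aryl ether synthesis on a crowded, electron-rich ring. The precursor is an acyclic syn-2-aryl-1,3-diol with both stereocentres in place. The forward closure must activate the primary hydroxyl beside the secondary benzylic one, and fluoride must free only the ring A phenol.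

**16 to 15.** The primary C2–O bond is traced back to a C2–Si bond, giving oxasilolane 15 (ring atoms O, Si, C2, C3, C4 in chroman numbering). A C2–B bond from hydroboration of the same alkene would have to find the right face of C3 without help; silicon hands that task to a tether. The forward oxidation only has to convert a primary alkyl–silicon bond, with one oxygen on silicon, into C–OH.

**15 to 14 and 13.** Cutting C2–Si and C3–H gives hydridosilyl ether 14 and, without the silyl group, allylic alcohol 13. The C3 stereocentre is gone and only C4 remains. Setting C3 by hydrogenation of a C3=C4 alkene or by protonation next to a C4 ketone would leave no control element or an epimerisable centre; here C3 is made once, irreversibly, from C4. The forward reaction is a tethered hydrosilylation that must close a five-membered ring with silicon on C2 and put hydrogen on one face of C3.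

**13 to 7 and 12.** The C3–C1' bond is cut, giving propargylic alcohol 7 and aryl Grignard reagent 12. The neighbouring cut, C3–C4 (an α-arylvinyl metal plus aldehyde 3), would give a racemic carbinol, and its correction would need asymmetric reduction of an enone flanked by two bulky sp2 groups of similar size. In 7 the skeleton lacks ring B altogether. The forward step is an arylmagnesiation of the alkyne that must place the aryl group on the internal carbon; the C4 alkoxide directs it, the same oxygen that later carries the silicon.

**7 to 3 through 6, 5 and 4.** The C4–H bond is cut to ynone 5 and the C3–C4 bond to aldehyde 3 and a silyl-capped acetylide. A ketone flanked by an ortho-substituted aryl group and a slender alkyne is a well-differentiated substrate for oxazaborolidine-catalysed reduction. The forward sequence is addition (to racemic 4), oxidation, asymmetric reduction (to 6) and C-desilylation.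

**3 to 2 and 1.** The formyl carbon, the future C4, is removed from the only free ortho position of phenol 1, and the phenol oxygen is the future O1. The triisopropylsilyl group is chosen for its resistance to migration onto neighbouring alkoxides and for its fluoride lability.

**12 to 11, 10 and 8.** The C–Mg bond comes from bromide 11, the bromine from symmetrical dibenzyl ether 10, and 10 from quinone 8 by reductive benzylation through hydroquinone 9. All four oxygens of ring B are present from the start and the two free positions of 10 are equivalent.

## Roads not taken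

**Alternative 1:** The cut is C2–C3, with C2 taken from the methyl carbon of an ortho-methoxy group. α-Diazo ketone A2 would be decomposed by a chiral dirhodium tetracarboxylate such as Rh2(PTTL)4 (the enantiomer giving the 3S product), and the carbene at C3 would insert into a C–H bond of the neighbouring OCH3 to give isoflavanone A1.
- Merits: ring C and C3 arise in one step, ring A needs no phenol protection, and the route is clearly shorter than the chosen one.
- Weak points: insertion into a methyl C–H through a six-membered transition state competes with attack of the carbene on the same methoxy oxygen, and the resulting oxonium ylide would rearrange to a benzofuranone. C3 in A1 lies between a ketone and an aryl ring and can racemise by enolisation. C4 must then be set by hydride reduction, which is not reliably trans-selective for isoflavanones. The acetates must finally be removed with base from an air-sensitive hydroquinone.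
- Comparison: the chosen plan sets against the shorter sequence that no stereocentre ever sits α to a carbonyl. C4 is fixed first by a well-differentiated ketone reduction, and C3 is derived from it in a single irreversible step.

**Alternative 2:** The cut is the aryl ether bond O1–C8a. Bromo alcohol A4, carrying both stereocentres, would be cyclised with Pd(OAc)2, a di-tert-butylphosphino biaryl ligand and Cs2CO3 to chroman A3; desilylation would give 18.
- Merits: ring A enters as a robust aryl bromide, so a phenol protecting group and the risk of silyl migration are avoided. In this respect the road is better than the chosen one.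
- Weak points: the coupling only closes the ring. Both stereocentres of A4 must come from elsewhere, most plausibly an aldol construction that passes through an α-aryl carbonyl at C3. Oxidative addition to a di-ortho-substituted, electron-rich bromide is slow, and the palladium alkoxide of a primary alcohol can undergo β-hydride elimination, which reduces the arene and oxidises C2.
- Comparison: the length is comparable. The chosen plan closes ring C by SN2 at a primary carbon without a metal, and its key step creates C3 instead of presupposing it.

**Alternative 3:** The cuts are C4a–C4 and O1–C2. Phenol 1 and 2-arylacrolein A6 would be joined with PhB(OH)2 and an acid catalyst in hot toluene; the ortho-quinone methide so formed closes by oxa-6π electrocyclisation to isoflav-3-ene A5.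
- Merits: this is the most convergent road. The whole skeleton is made in one step from unprotected 1, and syn hydroboration–oxidation of A5 (boron to C4, hydrogen to C3) would give the trans relationship of 18 by mechanism. In step count and in relative configuration it is as good as or better than the chosen plan.
- Weak points: A5 is achiral. The absolute configuration would rest on a reagent-controlled hydroboration of a hindered, trisubstituted alkene conjugated to two aryl rings, where enantioselectivity and the C4/C3 regiochemistry are both uncertain. A5 and A6 are sensitive to acid, air and polymerisation.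
- Comparison: the chosen plan sets against this an enantio-determining step of a predictable kind (aryl against alkynyl at a ketone) and an intramolecular relay of that centre to C3.

Key step: step 11

Remark: phenol 1 and quinone 8 are taken as catalogue compounds, and the target is read from its SMILES string as the (3S,4R)-trans isomer.

## Route

Step 1
Reactants: 1 2,3,4-trimethoxyphenol
Product: 2 2-hydroxy-3,4,5-trimethoxybenzaldehyde
Conditions: MgCl2, Et3N, (CH2O)n, MeCN, reflux; aq. HCl
Reagents that add atoms: formaldehyde (from paraformaldehyde), C=O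
Why: Magnesium-mediated ortho-formylation of a phenol: the magnesium phenoxide delivers formaldehyde to the only free ortho position (para is blocked by OMe), and the salicyl alcohol is oxidised in situ by hydride transfer to a second formaldehyde.

Step 2
Reactants: 2 2-hydroxy-3,4,5-trimethoxybenzaldehyde
Product: 3 3,4,5-trimethoxy-2-(triisopropylsilyloxy)benzaldehyde
Conditions: TIPSOTf, 2,6-lutidine, CH2Cl2, 0 °C to rt
Reagents that add atoms: triisopropylsilyl trifluoromethanesulfonate, CC(C)[Si](C(C)C)(C(C)C)OS(=O)(=O)C(F)(F)F
Why: O-silylation of a hindered, hydrogen-bonded phenol with a silyl triflate; the bulky group resists migration to the neighbouring alkoxides of steps 3 and 9 and is later removed by fluoride without touching benzyl ethers.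

Step 3
Reactants: 3 3,4,5-trimethoxy-2-(triisopropylsilyloxy)benzaldehyde
Product: 4 rac-1-[3,4,5-trimethoxy-2-(triisopropylsilyloxy)phenyl]-3-(trimethylsilyl)prop-2-yn-1-ol
Conditions: Me3SiC≡CH, n-BuLi, THF, −78 °C; then 3, −78 °C; AcOH quench at −78 °C
Reagents that add atoms: ethynyltrimethylsilane, C#C[Si](C)(C)C
Why: 1,2-Addition of a lithium acetylide to an aryl aldehyde forms the C3–C4 bond; the cold quench protonates the alkoxide before the silyl group can migrate, and the racemic centre is corrected in steps 4 and 5.

Step 4
Reactants: 4 rac-1-[3,4,5-trimethoxy-2-(triisopropylsilyloxy)phenyl]-3-(trimethylsilyl)prop-2-yn-1-ol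
Product: 5 1-[3,4,5-trimethoxy-2-(triisopropylsilyloxy)phenyl]-3-(trimethylsilyl)prop-2-yn-1-one
Conditions: MnO2 (activated), CH2Cl2, rt
Reagents that add atoms: none
Why: MnO2 oxidation of a benzylic, propargylic alcohol to the ynone; the neutral heterogeneous oxidant leaves both silyl groups and the electron-rich ring alone.

Step 5
Reactants: 5 1-[3,4,5-trimethoxy-2-(triisopropylsilyloxy)phenyl]-3-(trimethylsilyl)prop-2-yn-1-one
Product: 6 (S)-1-[3,4,5-trimethoxy-2-(triisopropylsilyloxy)phenyl]-3-(trimethylsilyl)prop-2-yn-1-ol
Conditions: (S)-Me-CBS oxazaborolidine (0.5 equiv), BH3·SMe2, THF, −30 °C; MeOH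
Reagents that add atoms: none
Why: Corey–Bakshi–Shibata reduction: the ketone binds the catalyst boron anti to the large ortho-substituted aryl group, with the slender alkyne as the small group, and hydride comes from the nitrogen-bound borane in the sense that turns acetophenone into (R)-1-phenylethanol with this catalyst. This sets C4 in the spatial arrangement of the target; the descriptor is S only because the silylalkynyl branch outranks the aryl group.

Step 6
Reactants: 6 (S)-1-[3,4,5-trimethoxy-2-(triisopropylsilyloxy)phenyl]-3-(trimethylsilyl)prop-2-yn-1-ol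
Product: 7 (R)-1-[3,4,5-trimethoxy-2-(triisopropylsilyloxy)phenyl]prop-2-yn-1-ol
Conditions: K2CO3 (cat.), MeOH, 0 °C
Reagents that add atoms: none
Why: Base-catalysed methanolysis of the C(sp)–Si bond, which is far faster than cleavage of the hindered aryl triisopropylsilyl ether at 0 °C; the stereocentre is untouched and the descriptor changes to R by priority only.

Step 7
Reactants: 8 2,3-dimethoxy-1,4-benzoquinone
Product: 10 1,4-bis(benzyloxy)-2,3-dimethoxybenzene, via 2,3-dimethoxyhydroquinone 9 (not isolated)
Conditions: Na2S2O4, Bu4NBr (cat.), THF/H2O, rt, N2; then KOH, BnBr (excess), rt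
Reagents that add atoms: benzyl bromide, BrCc1ccccc1
Why: One-pot reductive alkylation of a quinone: dithionite gives the hydroquinone, which is O-benzylated twice under phase transfer (Williamson ether synthesis) before air can reoxidise it.

Step 8
Reactants: 10 1,4-bis(benzyloxy)-2,3-dimethoxybenzene
Product: 11 1,4-bis(benzyloxy)-5-bromo-2,3-dimethoxybenzene
Conditions: NBS (1.0 equiv), MeCN, 0 °C
Reagents that add atoms: N-bromosuccinimide, O=C1CCC(=O)N1Br
Why: Electrophilic aromatic bromination of a tetraalkoxybenzene; the two free positions are equivalent by symmetry and the first bromine slows a second substitution.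

Step 9
Reactants: 11 1,4-bis(benzyloxy)-5-bromo-2,3-dimethoxybenzene; 7 (R)-1-[3,4,5-trimethoxy-2-(triisopropylsilyloxy)phenyl]prop-2-yn-1-ol
Product: 13 (R)-2-[2,5-bis(benzyloxy)-3,4-dimethoxyphenyl]-1-[3,4,5-trimethoxy-2-(triisopropylsilyloxy)phenyl]prop-2-en-1-ol, via arylmagnesium bromide 12 (not isolated)
Conditions: 11, Mg, THF, 50 °C; then CuI (copper iodide, 20 mol%), 7 (to 3.5 equiv of 12), THF, 0 °C to rt; aq. NH4Cl
Reagents that add atoms: none
Why: Copper-catalysed anti-arylmagnesiation of a propargylic alcohol: the magnesium alkoxide of 7 directs the aryl group to the proximal alkyne carbon and magnesium to the terminal carbon in a five-membered chelate, and protonation gives the 1,1-disubstituted alkene. The carbinol carbon is a spectator and keeps its configuration; the part of 12 that acts as base returns as 10 and can be re-brominated.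

Step 10
Reactants: 13 (R)-2-[2,5-bis(benzyloxy)-3,4-dimethoxyphenyl]-1-[3,4,5-trimethoxy-2-(triisopropylsilyloxy)phenyl]prop-2-en-1-ol
Product: 14 (R)-{2-[2,5-bis(benzyloxy)-3,4-dimethoxyphenyl]-1-[3,4,5-trimethoxy-2-(triisopropylsilyloxy)phenyl]prop-2-en-1-yloxy}dimethylsilane
Conditions: Me2SiHCl, Et3N, DMAP (cat.), CH2Cl2, 0 °C; filtered under N2 and used crude
Reagents that add atoms: chlorodimethylsilane, C[SiH](C)Cl
Why: O-Silylation of a secondary alcohol with a chlorosilane and amine base; the hydridosilyl ether is moisture-sensitive and is carried on directly.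

Step 11
Reactants: 14 (R)-{2-[2,5-bis(benzyloxy)-3,4-dimethoxyphenyl]-1-[3,4,5-trimethoxy-2-(triisopropylsilyloxy)phenyl]prop-2-en-1-yloxy}dimethylsilane
Product: 15 (4R,5R)-4-[2,5-bis(benzyloxy)-3,4-dimethoxyphenyl]-2,2-dimethyl-5-[3,4,5-trimethoxy-2-(triisopropylsilyloxy)phenyl]-1,2-oxasilolane
Conditions: Pt2[(CH2=CHSiMe2)2O]3 (1 mol% Pt), toluene, 50 °C
Reagents that add atoms: none
Why: Zerovalent platinum inserts into the Si–H bond of 14, the C2=C3 alkene inserts into Pt–H with hydrogen going to C3 and platinum to the terminal carbon C2 (a six-membered platinacycle), and C2–Si reductive elimination releases 15 (Chalk–Harrod cycle), so both new bonds form on one alkene face. The closest known reaction type is the platinum-catalysed intramolecular hydrosilylation of hydridosilyl ethers of 2-substituted allylic alcohols, which after oxidation gives syn-2-substituted 1,3-diols. The oxasilolane closes in the 5-endo-trig mode, both alkene carbons becoming ring atoms; the four-membered exo alternative is strained and would put silicon on the aryl-bearing carbon against the usual polarity of styrene hydrosilylation. The new stereocentre C3 is controlled by C4: the short O–Si tether makes the C4–O bond lean towards the face on which silicon reaches C2, the C4 hydrogen then lies near the alkene plane beside ring B, and ring A points to the opposite face, because the other rotamer would press the two ortho-substituted aryl rings together (allylic 1,2-strain). Hydrogen therefore arrives at C3 on the face away from ring A, giving the (4R,5R) isomer with the two ring hydrogens cis and the two aryl groups cis, which corresponds to the trans arrangement of ring B and hydroxyl in the chroman. The step needs this face selectivity and the silicon-to-C2 regiochemistry; the first is secured by the C4 stereocentre acting through the tether and the second by ring size. A neutral zerovalent platinum complex is used in place of the classical H2PtCl6 because 14 is an allylic, benzylic silyl ether that a strong acid could ionise.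

Step 12
Reactants: 15 (4R,5R)-4-[2,5-bis(benzyloxy)-3,4-dimethoxyphenyl]-2,2-dimethyl-5-[3,4,5-trimethoxy-2-(triisopropylsilyloxy)phenyl]-1,2-oxasilolane
Product: 16 (1R,2S)-2-[2,5-bis(benzyloxy)-3,4-dimethoxyphenyl]-1-[3,4,5-trimethoxy-2-(triisopropylsilyloxy)phenyl]propane-1,3-diol
Conditions: 30% H2O2, KF, KHCO3, THF/MeOH, rt to 40 °C
Reagents that add atoms: hydrogen peroxide, OO
Why: Tamao–Fleming oxidation: fluoride and hydroperoxide add to the alkoxysilane and C2 migrates from silicon to oxygen; C2 is a methylene and the C4–O bond is not broken, so both stereocentres are retained. Partial loss of the aryl silyl ether here would be harmless, since step 13 removes it.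

Step 13
Reactants: 16 (1R,2S)-2-[2,5-bis(benzyloxy)-3,4-dimethoxyphenyl]-1-[3,4,5-trimethoxy-2-(triisopropylsilyloxy)phenyl]propane-1,3-diol
Product: 17 (1R,2S)-2-[2,5-bis(benzyloxy)-3,4-dimethoxyphenyl]-1-(2-hydroxy-3,4,5-trimethoxyphenyl)propane-1,3-diol
Conditions: TBAF, AcOH, THF, 0 °C
Reagents that add atoms: none
Why: Fluoride cleavage of an aryl silyl ether, buffered with acetic acid so that no strongly basic phenoxide persists; benzyl ethers and both carbinols are inert.

Step 14
Reactants: 17 (1R,2S)-2-[2,5-bis(benzyloxy)-3,4-dimethoxyphenyl]-1-(2-hydroxy-3,4,5-trimethoxyphenyl)propane-1,3-diol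
Product: 18 (3S,4R)-3-[2,5-bis(benzyloxy)-3,4-dimethoxyphenyl]-6,7,8-trimethoxychroman-4-ol
Conditions: PPh3, DIAD, THF, 0 °C to rt
Reagents that add atoms: none
Why: Mitsunobu etherification: the unhindered primary hydroxyl is converted into the alkoxyphosphonium ion in preference to the crowded secondary benzylic one, and the phenoxide closes ring C by 6-exo-tet SN2 at C2. Neither stereocentre takes part.

Step 15
Reactants: 18 (3S,4R)-3-[2,5-bis(benzyloxy)-3,4-dimethoxyphenyl]-6,7,8-trimethoxychroman-4-ol
Product: 19 (3S,4R)-3-(2,5-dihydroxy-3,4-dimethoxyphenyl)-6,7,8-trimethoxychroman-4-ol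
Conditions: H2 (1 atm), Pd/C (10 wt%), EtOAc, rt; work-up under argon
Reagents that add atoms: none
Why: Hydrogenolysis of aryl benzyl ethers in a neutral solvent; without acid the benzylic C4–O bond is cleaved much more slowly than O-benzyl, and the hydroquinone is released under a reducing atmosphere.

## Compound list

1 | 2,3,4-trimethoxyphenol | COc1ccc(O)c(OC)c1OC | starting material
2 | 2-hydroxy-3,4,5-trimethoxybenzaldehyde | O=Cc1cc(OC)c(OC)c(OC)c1O | intermediate
3 | 3,4,5-trimethoxy-2-(triisopropylsilyloxy)benzaldehyde | O=Cc1cc(OC)c(OC)c(OC)c1O[Si](C(C)C)(C(C)C)C(C)C | intermediate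
4 | rac-1-[3,4,5-trimethoxy-2-(triisopropylsilyloxy)phenyl]-3-(trimethylsilyl)prop-2-yn-1-ol | C[Si](C)(C)C#CC(O)c1cc(OC)c(OC)c(OC)c1O[Si](C(C)C)(C(C)C)C(C)C | intermediate
5 | 1-[3,4,5-trimethoxy-2-(triisopropylsilyloxy)phenyl]-3-(trimethylsilyl)prop-2-yn-1-one | C[Si](C)(C)C#CC(=O)c1cc(OC)c(OC)c(OC)c1O[Si](C(C)C)(C(C)C)C(C)C | intermediate
6 | (S)-1-[3,4,5-trimethoxy-2-(triisopropylsilyloxy)phenyl]-3-(trimethylsilyl)prop-2-yn-1-ol | C[Si](C)(C)C#C[C@H](c1cc(OC)c(OC)c(OC)c1O[Si](C(C)C)(C(C)C)C(C)C)O | intermediate
7 | (R)-1-[3,4,5-trimethoxy-2-(triisopropylsilyloxy)phenyl]prop-2-yn-1-ol | C#C[C@H](c1cc(OC)c(OC)c(OC)c1O[Si](C(C)C)(C(C)C)C(C)C)O | intermediate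
8 | 2,3-dimethoxy-1,4-benzoquinone | COC1=C(OC)C(=O)C=CC1=O | starting material
9 | 2,3-dimethoxyhydroquinone (2,3-dimethoxybenzene-1,4-diol) | COc1c(O)ccc(O)c1OC | intermediate (not isolated)
10 | 1,4-bis(benzyloxy)-2,3-dimethoxybenzene | COc1c(OCc2ccccc2)ccc(OCc2ccccc2)c1OC | intermediate
11 | 1,4-bis(benzyloxy)-5-bromo-2,3-dimethoxybenzene | COc1c(OCc2ccccc2)cc(Br)c(OCc2ccccc2)c1OC | intermediate
12 | [2,5-bis(benzyloxy)-3,4-dimethoxyphenyl]magnesium bromide | COc1c(OCc2ccccc2)cc([Mg]Br)c(OCc2ccccc2)c1OC | intermediate (not isolated)
13 | (R)-2-[2,5-bis(benzyloxy)-3,4-dimethoxyphenyl]-1-[3,4,5-trimethoxy-2-(triisopropylsilyloxy)phenyl]prop-2-en-1-ol | C=C(c1cc(OCc2ccccc2)c(OC)c(OC)c1OCc1ccccc1)[C@H](c1cc(OC)c(OC)c(OC)c1O[Si](C(C)C)(C(C)C)C(C)C)O | intermediate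
14 | (R)-{2-[2,5-bis(benzyloxy)-3,4-dimethoxyphenyl]-1-[3,4,5-trimethoxy-2-(triisopropylsilyloxy)phenyl]prop-2-en-1-yloxy}dimethylsilane | C=C(c1cc(OCc2ccccc2)c(OC)c(OC)c1OCc1ccccc1)[C@H](c1cc(OC)c(OC)c(OC)c1O[Si](C(C)C)(C(C)C)C(C)C)O[SiH](C)C | intermediate
15 | (4R,5R)-4-[2,5-bis(benzyloxy)-3,4-dimethoxyphenyl]-2,2-dimethyl-5-[3,4,5-trimethoxy-2-(triisopropylsilyloxy)phenyl]-1,2-oxasilolane | C[Si]1(C)C[C@H](c2cc(OCc3ccccc3)c(OC)c(OC)c2OCc2ccccc2)[C@H](c2cc(OC)c(OC)c(OC)c2O[Si](C(C)C)(C(C)C)C(C)C)O1 | intermediate
16 | (1R,2S)-2-[2,5-bis(benzyloxy)-3,4-dimethoxyphenyl]-1-[3,4,5-trimethoxy-2-(triisopropylsilyloxy)phenyl]propane-1,3-diol | OC[C@H](c1cc(OCc2ccccc2)c(OC)c(OC)c1OCc1ccccc1)[C@H](c1cc(OC)c(OC)c(OC)c1O[Si](C(C)C)(C(C)C)C(C)C)O | intermediate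
17 | (1R,2S)-2-[2,5-bis(benzyloxy)-3,4-dimethoxyphenyl]-1-(2-hydroxy-3,4,5-trimethoxyphenyl)propane-1,3-diol | OC[C@H](c1cc(OCc2ccccc2)c(OC)c(OC)c1OCc1ccccc1)[C@H](c1cc(OC)c(OC)c(OC)c1O)O | intermediate
18 | (3S,4R)-3-[2,5-bis(benzyloxy)-3,4-dimethoxyphenyl]-6,7,8-trimethoxychroman-4-ol | COc1cc2c(c(OC)c1OC)OC[C@H](c1cc(OCc3ccccc3)c(OC)c(OC)c1OCc1ccccc1)[C@H]2O | intermediate
19 | (3S,4R)-3-(2,5-dihydroxy-3,4-dimethoxyphenyl)-6,7,8-trimethoxychroman-4-ol | COc1cc2c(c(OC)c1OC)OC[C@H](c1cc(O)c(OC)c(OC)c1O)[C@H]2O | target

## Step count and risks

Total step count: 15. Longest linear sequence: 13 steps (steps 1 to 6, then 9 to 15); the ring B branch (steps 7 and 8) joins at step 9.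

**Step 11 (key step).** The C4 hydrogen of 14 is allylic and benzylic, so a platinum hydride may isomerise the allylic silyl ether to a silyl enol ether before the slow 5-endo closure onto a hindered 1,1-disubstituted alkene. Intermolecular hydrosilylation may then take over, and face selectivity at C3 may be incomplete if the rotamer preference is weaker than expected. The fallback sets out from 13. Silylation with TBSOTf and 2,6-lutidine would give tert-butyldimethylsilyl ether F1. Hydroboration with catecholborane catalysed by Rh(PPh3)3Cl, followed by NaOH/H2O2, is known to favour the syn product from silyl ethers of 2-substituted allylic alcohols and would give primary alcohol F2. TBAF would then remove both silyl groups and rejoin the route at 17.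

**Step 9.** During the long reaction at room temperature the triisopropylsilyl group may migrate from the phenol oxygen to the neighbouring magnesium alkoxide, which removes the directing group. Carbometallation between two ortho-substituted partners may also be sluggish while 12 is consumed as base. The fallback sets out from 7 and involves no alkoxide. Hydrostannation with Bu3SnH catalysed by Mo(CO)3(CNtBu)3 would place tin on the internal carbon and give (S)-2-(tributylstannyl)-1-[3,4,5-trimethoxy-2-(triisopropylsilyloxy)phenyl]prop-2-en-1-ol F3. Stille coupling of this stannane with 11 (Pd(PPh3)4, CuCl, LiCl, DMSO, fluoride-free) would rejoin the route at 13.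

**Step 5.** The ortho-silyloxyaryl ketone is twisted out of conjugation, which may narrow its size advantage over the silylalkyne, and uncatalysed borane reduction may compete; either process erodes enantioselectivity. The fallback sets out from 3 and returns at 6, bypassing 4 and 5: a catalytic enantioselective alkynylation with the alkynylzinc made from ethynyltrimethylsilane and Et2Zn, Ti(OiPr)4 and the BINOL enantiomer assigned by the established facial model. It makes no new compound.

**Step 14.** Activation of the benzylic C4 hydroxyl in place of the primary one would cause ortho-quinone methide formation, elimination or epimerisation at C4. The fallback sets out from 16. Selective sulfonylation of the primary hydroxyl (TsCl, Et3N, Bu2SnO cat.) would give (2S,3R)-2-[2,5-bis(benzyloxy)-3,4-dimethoxyphenyl]-3-hydroxy-3-[3,4,5-trimethoxy-2-(triisopropylsilyloxy)phenyl]propyl 4-methylbenzenesulfonate F4. TBAF would then free the phenoxide, which displaces the sulfonate and rejoins the route at 18.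

**Step 15.** Once debenzylation is complete, hydrogenolysis may continue at the benzylic C4–O bond, and the hydroquinone may be oxidised by air during work-up. The fallback sets out from 18 and returns at 19: electron-transfer cleavage of the benzyl ethers with lithium naphthalenide (LiC10H8) in THF at −78 °C, with C4–O present as its lithium alkoxide, which is not cleaved, followed by a degassed NH4Cl quench. It makes no new compound.

## Further compounds

F1 | step 11 | (R)-tert-butyl{2-[2,5-bis(benzyloxy)-3,4-dimethoxyphenyl]-1-[3,4,5-trimethoxy-2-(triisopropylsilyloxy)phenyl]prop-2-en-1-yloxy}dimethylsilane | C=C(c1cc(OCc2ccccc2)c(OC)c(OC)c1OCc1ccccc1)[C@H](c1cc(OC)c(OC)c(OC)c1O[Si](C(C)C)(C(C)C)C(C)C)O[Si](C)(C)C(C)(C)C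
F2 | step 11 | (2S,3R)-2-[2,5-bis(benzyloxy)-3,4-dimethoxyphenyl]-3-(tert-butyldimethylsilyloxy)-3-[3,4,5-trimethoxy-2-(triisopropylsilyloxy)phenyl]propan-1-ol | OC[C@H](c1cc(OCc2ccccc2)c(OC)c(OC)c1OCc1ccccc1)[C@H](c1cc(OC)c(OC)c(OC)c1O[Si](C(C)C)(C(C)C)C(C)C)O[Si](C)(C)C(C)(C)C
F3 | step 9 | (S)-2-(tributylstannyl)-1-[3,4,5-trimethoxy-2-(triisopropylsilyloxy)phenyl]prop-2-en-1-ol | C=C([Sn](CCCC)(CCCC)CCCC)[C@H](c1cc(OC)c(OC)c(OC)c1O[Si](C(C)C)(C(C)C)C(C)C)O
F0 | step 5 | none | none
F4 | step 14 | (2S,3R)-2-[2,5-bis(benzyloxy)-3,4-dimethoxyphenyl]-3-hydroxy-3-[3,4,5-trimethoxy-2-(triisopropylsilyloxy)phenyl]propyl 4-methylbenzenesulfonate | Cc1ccc(cc1)S(=O)(=O)OC[C@H](c1cc(OCc2ccccc2)c(OC)c(OC)c1OCc1ccccc1)[C@H](c1cc(OC)c(OC)c(OC)c1O[Si](C(C)C)(C(C)C)C(C)C)O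
F0 | step 15 | none | none
A1 | alternative 1 | (3S)-2',5'-diacetoxy-3',4',6,7,8-pentamethoxyisoflavanone | COc1cc2c(c(OC)c1OC)OC[C@H](c1cc(OC(C)=O)c(OC)c(OC)c1OC(C)=O)C2=O
A2 | alternative 1 | 2-diazo-2-(2,5-diacetoxy-3,4-dimethoxyphenyl)-1-(2,3,4,5-tetramethoxyphenyl)ethan-1-one | COc1cc(C(=O)C(=[N+]=[N-])c2cc(OC(C)=O)c(OC)c(OC)c2OC(C)=O)c(OC)c(OC)c1OC
A3 | alternative 2 | (3S,4R)-3-[2,5-bis(benzyloxy)-3,4-dimethoxyphenyl]-4-(tert-butyldimethylsilyloxy)-6,7,8-trimethoxychroman | COc1cc2c(c(OC)c1OC)OC[C@H](c1cc(OCc3ccccc3)c(OC)c(OC)c1OCc1ccccc1)[C@H]2O[Si](C)(C)C(C)(C)C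
A4 | alternative 2 | (2S,3R)-2-[2,5-bis(benzyloxy)-3,4-dimethoxyphenyl]-3-(2-bromo-3,4,5-trimethoxyphenyl)-3-(tert-butyldimethylsilyloxy)propan-1-ol | OC[C@H](c1cc(OCc2ccccc2)c(OC)c(OC)c1OCc1ccccc1)[C@H](c1cc(OC)c(OC)c(OC)c1Br)O[Si](C)(C)C(C)(C)C
A5 | alternative 3 | 3-[2,5-bis(benzyloxy)-3,4-dimethoxyphenyl]-6,7,8-trimethoxy-2H-chromene | COc1cc2c(c(OC)c1OC)OCC(c1cc(OCc3ccccc3)c(OC)c(OC)c1OCc1ccccc1)=C2
A6 | alternative 3 | 2-[2,5-bis(benzyloxy)-3,4-dimethoxyphenyl]prop-2-enal | C=C(C=O)c1cc(OCc2ccccc2)c(OC)c(OC)c1OCc1ccccc1
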